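## Retrosynthetic overview

1. Feature: in the cyclohexene (ring C1 = fully substituted carbinol carrying C7H2OBz, C2–OBz, C3=C4, C5–OBz, C6–OH) the C1–C2 bond lies between the C3=C4 double bond and C7. With C7 as an aldehyde this is a γ,δ-unsaturated carbonyl unit, the product pattern of a Claisen rearrangement.
2. Key disconnection: cutting C1–C2 and rejoining C4 to the C7 oxygen gives a dihydropyran, a D-gluco 2-benzoyloxy glycal with a (Z)-2-benzoyloxyvinyl group on sugar C5 (sugar C2, C7, C6, C5, C4, C3 become ring C1 to C6; sugar C1 becomes C7).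
3. The Z enol benzoate comes from Ru-catalysed anti-Markovnikov addition of benzoic acid to a C5-ethynyl glycal; the glycal from the lactol (bromination, E2); the alkyne from the C6 aldehyde by Ohira–Bestmann homologation, run while O2 and O4 are silyl ethers, before any benzoate is present.
4. Ring order: the pyran is the D-glucose ring (bought as thioglycoside 1); the carbocycle is the only ring formed (step 11), at the expense of the pyran. The endgame is aldehyde reduction, tertiary-to-primary benzoyl shift and desilylation.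

Key step: step 11

Assumption: thioglycoside 1 is taken as the purchasable form of D-glucose; "sugar C1–C7" is the heptose numbering and "ring C1–C7" the target numbering used above.

## Route

Step 1
Reactants: 1 phenyl 4,6-O-[(R)-benzylidene]-1-thio-β-D-glucopyranoside
Product: 2 phenyl 4,6-O-benzylidene-3-O-(tert-butyldimethylsilyl)-1-thio-β-D-glucopyranoside
Conditions: TBSCl (1.3 equiv), imidazole, DMF, 0 °C → rt
Reagents that add atoms: tert-butyldimethylsilyl chloride, CC(C)(C)[Si](C)(C)Cl
Why: Regioselective silylation: in 4,6-O-benzylidene β-thioglucosides O3 is the more accessible and more nucleophilic hydroxyl (O2 is deactivated and shielded by the thiophenyl-bearing anomeric carbon), so the bulky chloride should silylate O3; no stereocentre is touched.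

Step 2
Reactants: 2 phenyl 4,6-O-benzylidene-3-O-(tert-butyldimethylsilyl)-1-thio-β-D-glucopyranoside
Product: 3 phenyl 3-O-(tert-butyldimethylsilyl)-1-thio-β-D-glucopyranoside
Conditions: EtSH, TsOH·H2O (cat.), CH2Cl2, rt
Reagents that add atoms: none
Why: Acid-catalysed transthioacetalisation should remove the benzylidene acetal under aprotic conditions that a secondary silyl ether and the thioglycoside tolerate.

Step 3
Reactants: 3 phenyl 3-O-(tert-butyldimethylsilyl)-1-thio-β-D-glucopyranoside
Product: 4 phenyl 3-O-(tert-butyldimethylsilyl)-2,4,6-tris-O-(triethylsilyl)-1-thio-β-D-glucopyranoside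
Conditions: TESOTf (3.5 equiv), 2,6-lutidine, CH2Cl2, −40 → 0 °C
Reagents that add atoms: triethylsilyl trifluoromethanesulfonate, CC[Si](CC)(CC)OS(=O)(=O)C(F)(F)F
Why: Exhaustive silylation with the reactive triflate should cap the two hindered secondary hydroxyls beside the TBS ether and O6, giving base-stable, non-leaving groups at O2 and O4 for the aldehyde stage.

Step 4
Reactants: 4 phenyl 3-O-(tert-butyldimethylsilyl)-2,4,6-tris-O-(triethylsilyl)-1-thio-β-D-glucopyranoside
Product: 5 phenyl 3-O-(tert-butyldimethylsilyl)-2,4-bis-O-(triethylsilyl)-1-thio-β-D-gluco-hexodialdo-1,5-pyranoside (C6 aldehyde)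
Conditions: (COCl)2, DMSO, CH2Cl2, −78 → −35 °C; then Et3N, → 0 °C
Reagents that add atoms: none
Why: Swern oxidation applied directly to the silyl ether: the chlorosulfonium salt should cleave only the unhindered primary triethylsilyl ether and the alkoxysulfonium ion collapses to the aldehyde on adding the amine, while the 4-O-silyl group is too poor a leaving group for β-elimination and the cold conditions should avoid C5 epimerisation.

Step 5
Reactants: 5 phenyl 3-O-(tert-butyldimethylsilyl)-2,4-bis-O-(triethylsilyl)-1-thio-β-D-gluco-hexodialdo-1,5-pyranoside; 6 dimethyl (1-diazo-2-oxopropyl)phosphonate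
Product: 7 phenyl 3-O-(tert-butyldimethylsilyl)-6,7-dideoxy-2,4-bis-O-(triethylsilyl)-1-thio-β-D-gluco-hept-6-ynopyranoside
Conditions: K2CO3, MeOH, 0 °C → rt
Reagents that add atoms: dimethyl (1-diazo-2-oxopropyl)phosphonate, COP(=O)(OC)C(=[N+]=[N-])C(C)=O
Why: Ohira–Bestmann (Seyferth–Gilbert) homologation: methoxide unmasks the diazomethylphosphonate anion, which turns the aldehyde into the terminal alkyne through the diazoalkene and a 1,2-hydride shift; silyl ethers and the thioglycoside are stable to K2CO3/MeOH and no ester is yet present.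

Step 6
Reactants: 7 phenyl 3-O-(tert-butyldimethylsilyl)-6,7-dideoxy-2,4-bis-O-(triethylsilyl)-1-thio-β-D-gluco-hept-6-ynopyranoside
Product: 8 phenyl 3-O-(tert-butyldimethylsilyl)-6,7-dideoxy-1-thio-β-D-gluco-hept-6-ynopyranoside
Conditions: PPTS, MeOH/CH2Cl2, rt
Reagents that add atoms: none
Why: Mild acid-catalysed methanolysis should cleave the triethylsilyl ethers and leave the far more robust tert-butyldimethylsilyl ether in place.

Step 7
Reactants: 8 phenyl 3-O-(tert-butyldimethylsilyl)-6,7-dideoxy-1-thio-β-D-gluco-hept-6-ynopyranoside; 9 benzoyl chloride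
Product: 10 phenyl 2,4-di-O-benzoyl-3-O-(tert-butyldimethylsilyl)-6,7-dideoxy-1-thio-β-D-gluco-hept-6-ynopyranoside
Conditions: BzCl (3 equiv), pyridine, DMAP (cat.), 0 → 40 °C
Reagents that add atoms: benzoyl chloride, O=C(Cl)c1ccccc1
Why: DMAP-catalysed acylation should benzoylate both secondary hydroxyls; the aldehyde stage is past, so the 4-O-benzoate can no longer be lost by β-elimination.

Step 8
Reactants: 10 phenyl 2,4-di-O-benzoyl-3-O-(tert-butyldimethylsilyl)-6,7-dideoxy-1-thio-β-D-gluco-hept-6-ynopyranoside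
Product: 11 2,4-di-O-benzoyl-3-O-(tert-butyldimethylsilyl)-6,7-dideoxy-D-gluco-hept-6-ynopyranose (lactol; anomeric mixture)
Conditions: NBS, acetone/H2O (9:1), 0 °C
Reagents that add atoms: water, O
Why: Bromonium activation of the thioglycoside sulfur and capture of the 2-O-benzoyl-stabilised oxocarbenium ion by water should give the hemiacetal, the electron-poor terminal alkyne being inert to NBS under these conditions.

Step 9
Reactants: 11 2,4-di-O-benzoyl-3-O-(tert-butyldimethylsilyl)-6,7-dideoxy-D-gluco-hept-6-ynopyranose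
Product: 13 1,5-anhydro-2,4-di-O-benzoyl-3-O-(tert-butyldimethylsilyl)-6,7-dideoxy-D-arabino-hept-1-en-6-ynitol (2-benzoyloxy glycal with ethynyl on C5), via α-glycosyl bromide 12 (not isolated)
Conditions: PPh3, CBr4, CH2Cl2, 0 °C → rt; then DBU, 0 °C → rt
Reagents that add atoms: none
Why: Appel bromination of the lactol should give the glycosyl bromide, which settles as the axial α-anomer, and DBU then removes the axial H2 antiperiplanar to bromide (E2), the standard entry to 2-acyloxy glycals; the neutral bromination spares silyl ether and alkyne.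

Step 10
Reactants: 13 1,5-anhydro-2,4-di-O-benzoyl-3-O-(tert-butyldimethylsilyl)-6,7-dideoxy-D-arabino-hept-1-en-6-ynitol; 14 benzoic acid
Product: 15 1,5-anhydro-2,4,7-tri-O-benzoyl-3-O-(tert-butyldimethylsilyl)-6-deoxy-D-arabino-hepta-1,6(Z)-dienitol (glycal with (Z)-2-benzoyloxyvinyl on C5)
Conditions: PhCO2H (1.2 equiv), Ru(η3-CH2C(CH3)CH2)2(Ph2P(CH2)4PPh2) (5 mol %), toluene, 65 °C
Reagents that add atoms: benzoic acid, OC(=O)c1ccccc1
Why: Ru-catalysed anti-Markovnikov hydro-acyloxylation of a terminal alkyne: benzoate adds to the electrophilic α-carbon of a ruthenium vinylidene and protonolysis should deliver the 1-alkenyl ester with Z geometry, the acyloxy-deactivated glycal double bond not adding the weak acid.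

Step 11
Reactants: 15 1,5-anhydro-2,4,7-tri-O-benzoyl-3-O-(tert-butyldimethylsilyl)-6-deoxy-D-arabino-hepta-1,6(Z)-dienitol
Product: 16 (1R,2R,5R,6S)-6-[(tert-butyldimethylsilyl)oxy]-1-formylcyclohex-3-ene-1,2,5-triyl tribenzoate
Conditions: 1,2-dichlorobenzene (0.02 M, degassed), 2,6-di-tert-butyl-4-methylpyridine (0.2 equiv), sealed tube, 220–230 °C
Reagents that add atoms: none
Why: Heating takes the allyl vinyl ether sugar C2=C1–O5–C5–C6=C7 through a concerted, suprafacial [3,3]-sigmatropic (Claisen) shift in which C2–C7 forms as O5–C5 breaks, and the new C1=O makes it irreversible. The closest known reaction type is the thermal Claisen rearrangement of 2-alkenyl-3,4-dihydro-2H-pyrans (C5-vinyl glycals) to cyclohex-3-ene-1-carbaldehydes. The six-membered carbocycle (sugar C2, C3, C4, C5, C6, C7) closes by bonding of the enol ether carbon to the vinyl terminus across a boat-shaped, bicyclo[2.2.2]octane-like array, the only one the C3–C4 tether permits, and the pyran is opened in the same event. The quaternary centre (ring C1) is fixed by the C5 stereocentre of D-glucose, because C7 can reach sugar C2 only on the face that carries the C5 side chain, which puts the formyl group trans and the benzoate cis to the C3 silyloxy group. The secondary centre (ring C2) is fixed by the Z geometry of the enol benzoate, which in the boat array turns the C7 benzoate to the ring face opposite the formyl group, cis to the tertiary benzoate. The step therefore needs only the geometric purity of 15 and freedom from competing thermal pathways: the ether (not an ester) at O3 removes the allylic-ester shift of the glycal, and the acyloxy donor at the allyl terminus should lower the barrier.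

Step 12
Reactants: 16 (1R,2R,5R,6S)-6-[(tert-butyldimethylsilyl)oxy]-1-formylcyclohex-3-ene-1,2,5-triyl tribenzoate
Product: 18 [(1R,2R,5R,6S)-2,5-bis(benzoyloxy)-6-[(tert-butyldimethylsilyl)oxy]-1-hydroxycyclohex-3-en-1-yl]methyl benzoate, via primary alcohol 17 (not isolated)
Conditions: NaBH4, THF/MeOH (10:1), −40 → 0 °C; then Et3N, DMAP (cat.), CH2Cl2, rt
Reagents that add atoms: none
Why: Borohydride reduces the hindered, non-enolisable aldehyde, and the new primary oxygen should take over the neighbouring tertiary benzoate through a five-membered orthoester intermediate (1,2 O-to-O acyl shift) completed by the amine base; with O6 silylated, the primary/secondary tribenzoate with free tertiary OH is the thermodynamic sink.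

Step 13
Reactants: 18 [(1R,2R,5R,6S)-2,5-bis(benzoyloxy)-6-[(tert-butyldimethylsilyl)oxy]-1-hydroxycyclohex-3-en-1-yl]methyl benzoate
Product: 19 [(1S,2R,5R,6S)-2,5-bis(benzoyloxy)-1,6-dihydroxycyclohex-3-en-1-yl]methyl benzoate (CNP0128482.1)
Conditions: HF·pyridine, pyridine, THF, 0 °C → rt
Reagents that add atoms: none
Why: Fluoride-mediated desilylation under buffered acidic conditions should free the C6 hydroxyl without cleaving or shifting benzoates.

## Compound list

1 | phenyl 4,6-O-[(R)-benzylidene]-1-thio-β-D-glucopyranoside | c1ccccc1S[C@@H]1O[C@@H]2CO[C@@H](c3ccccc3)O[C@H]2[C@H](O)[C@H]1O | starting material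
2 | phenyl 4,6-O-benzylidene-3-O-(tert-butyldimethylsilyl)-1-thio-β-D-glucopyranoside | c1ccccc1S[C@@H]1O[C@@H]2CO[C@@H](c3ccccc3)O[C@H]2[C@H](O[Si](C)(C)C(C)(C)C)[C@H]1O | intermediate
3 | phenyl 3-O-(tert-butyldimethylsilyl)-1-thio-β-D-glucopyranoside | c1ccccc1S[C@@H]1O[C@H](CO)[C@@H](O)[C@H](O[Si](C)(C)C(C)(C)C)[C@H]1O | intermediate
4 | phenyl 3-O-(tert-butyldimethylsilyl)-2,4,6-tris-O-(triethylsilyl)-1-thio-β-D-glucopyranoside | c1ccccc1S[C@@H]1O[C@H](CO[Si](CC)(CC)CC)[C@@H](O[Si](CC)(CC)CC)[C@H](O[Si](C)(C)C(C)(C)C)[C@H]1O[Si](CC)(CC)CC | intermediate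
5 | phenyl 3-O-(tert-butyldimethylsilyl)-2,4-bis-O-(triethylsilyl)-1-thio-β-D-gluco-hexodialdo-1,5-pyranoside | c1ccccc1S[C@@H]1O[C@H](C=O)[C@@H](O[Si](CC)(CC)CC)[C@H](O[Si](C)(C)C(C)(C)C)[C@H]1O[Si](CC)(CC)CC | intermediate
6 | dimethyl (1-diazo-2-oxopropyl)phosphonate | COP(=O)(OC)C(=[N+]=[N-])C(C)=O | starting material
7 | phenyl 3-O-(tert-butyldimethylsilyl)-6,7-dideoxy-2,4-bis-O-(triethylsilyl)-1-thio-β-D-gluco-hept-6-ynopyranoside | c1ccccc1S[C@@H]1O[C@H](C#C)[C@@H](O[Si](CC)(CC)CC)[C@H](O[Si](C)(C)C(C)(C)C)[C@H]1O[Si](CC)(CC)CC | intermediate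
8 | phenyl 3-O-(tert-butyldimethylsilyl)-6,7-dideoxy-1-thio-β-D-gluco-hept-6-ynopyranoside | c1ccccc1S[C@@H]1O[C@H](C#C)[C@@H](O)[C@H](O[Si](C)(C)C(C)(C)C)[C@H]1O | intermediate
9 | benzoyl chloride | O=C(Cl)c1ccccc1 | starting material
10 | phenyl 2,4-di-O-benzoyl-3-O-(tert-butyldimethylsilyl)-6,7-dideoxy-1-thio-β-D-gluco-hept-6-ynopyranoside | c1ccccc1S[C@@H]1O[C@H](C#C)[C@@H](OC(=O)c2ccccc2)[C@H](O[Si](C)(C)C(C)(C)C)[C@H]1OC(=O)c1ccccc1 | intermediate
11 | 2,4-di-O-benzoyl-3-O-(tert-butyldimethylsilyl)-6,7-dideoxy-D-gluco-hept-6-ynopyranose (lactol, anomeric mixture) | OC1O[C@H](C#C)[C@@H](OC(=O)c2ccccc2)[C@H](O[Si](C)(C)C(C)(C)C)[C@H]1OC(=O)c1ccccc1 | intermediate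
12 | 2,4-di-O-benzoyl-3-O-(tert-butyldimethylsilyl)-6,7-dideoxy-α-D-gluco-hept-6-ynopyranosyl bromide | Br[C@H]1O[C@H](C#C)[C@@H](OC(=O)c2ccccc2)[C@H](O[Si](C)(C)C(C)(C)C)[C@H]1OC(=O)c1ccccc1 | intermediate
13 | 1,5-anhydro-2,4-di-O-benzoyl-3-O-(tert-butyldimethylsilyl)-6,7-dideoxy-D-arabino-hept-1-en-6-ynitol | C#C[C@H]1OC=C(OC(=O)c2ccccc2)[C@@H](O[Si](C)(C)C(C)(C)C)[C@@H]1OC(=O)c1ccccc1 | intermediate
14 | benzoic acid | OC(=O)c1ccccc1 | starting material
15 | 1,5-anhydro-2,4,7-tri-O-benzoyl-3-O-(tert-butyldimethylsilyl)-6-deoxy-D-arabino-hepta-1,6(Z)-dienitol | O=C(c1ccccc1)O/C=C\[C@H]1OC=C(OC(=O)c2ccccc2)[C@@H](O[Si](C)(C)C(C)(C)C)[C@@H]1OC(=O)c1ccccc1 | intermediate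
16 | (1R,2R,5R,6S)-6-[(tert-butyldimethylsilyl)oxy]-1-formylcyclohex-3-ene-1,2,5-triyl tribenzoate (C1–OBz, C2–OBz and C6–OSi on one face; CHO and C5–OBz on the other) | O=C[C@@]1(OC(=O)c2ccccc2)[C@H](OC(=O)c2ccccc2)C=C[C@@H](OC(=O)c2ccccc2)[C@@H]1O[Si](C)(C)C(C)(C)C | intermediate
17 | (1R,2R,5R,6S)-6-[(tert-butyldimethylsilyl)oxy]-1-(hydroxymethyl)cyclohex-3-ene-1,2,5-triyl tribenzoate | OC[C@@]1(OC(=O)c2ccccc2)[C@H](OC(=O)c2ccccc2)C=C[C@@H](OC(=O)c2ccccc2)[C@@H]1O[Si](C)(C)C(C)(C)C | intermediate
18 | [(1R,2R,5R,6S)-2,5-bis(benzoyloxy)-6-[(tert-butyldimethylsilyl)oxy]-1-hydroxycyclohex-3-en-1-yl]methyl benzoate | O=C(OC[C@@]1(O)[C@H](OC(=O)c2ccccc2)C=C[C@@H](OC(=O)c2ccccc2)[C@@H]1O[Si](C)(C)C(C)(C)C)c1ccccc1 | intermediate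
19 | [(1S,2R,5R,6S)-2,5-bis(benzoyloxy)-1,6-dihydroxycyclohex-3-en-1-yl]methyl benzoate | O=C(OC[C@@]1(O)[C@H](OC(=O)c2ccccc2)C=C[C@@H](OC(=O)c2ccccc2)[C@@H]1O)c1ccccc1 | target

## Step count and risks

Total step count: 13. Longest linear sequence: 13 steps (1 to 19).

**Step 11 (Claisen ring closure).** The boat array forces the Z benzoate on C7 and the silyloxy group on C3 onto the same side, so the shift may be slow. At the temperature then needed, thermal loss of benzoic acid, Z/E isomerisation of the enol ester or transposition of the allylic benzoates in the product could compete. The fallback keeps the same bond construction but moves it to the ester-enolate level, where it should run at or below 80 °C. It sets out from lactol 11 and comes back at alcohol 17. Lactol 11 is oxidised with Dess–Martin periodinane to 2,4-di-O-benzoyl-3-O-(tert-butyldimethylsilyl)-6,7-dideoxy-D-gluco-hept-6-ynono-1,5-lactone F1. Addition of benzoic acid 14 under the conditions of step 10 gives the Z enol benzoate lactone F2. LiN(SiMe3)2 with Me3SiCl present (THF, −78 °C) traps the lactone enolate as the trimethylsilyl ketene acetal F3 before the C3 silyloxy group can be eliminated. Warming (toluene, rt to 80 °C) should bring about the Ireland–Claisen ring contraction through the same tether-enforced boat to the trimethylsilyl ester F4. Aqueous work-up gives the carboxylic acid F5, and BH3·THF at 0 °C reduces the acid in the presence of the benzoates to 17, which is carried on to 18 with Et3N/DMAP as in step 12.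

**Step 10 (hydro-acyloxylation).** Regio- or stereocontrol may be incomplete on this hindered propargylic ether (geminal enol ester or E isomer), or benzoic acid may add to the glycal. The fallback builds the Z C–O bond by stereoretentive coupling. It sets out from alkyne 13 and comes back at 15. Rh-catalysed trans-hydroboration with pinacolborane ([RhCl(1,5-cyclooctadiene)]2, P(i-Pr)3, Et3N) should give the (Z)-alkenyl pinacolboronate F6. KHF2 converts it into the potassium (Z)-alkenyltrifluoroborate F7. Cu(OAc)2-catalysed oxidative coupling with benzoic acid 14 (DMAP, O2, 4 Å sieves) then forms the enol benzoate 15 with retention of the double-bond geometry.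

**Step 4 (direct oxidation of the primary silyl ether).** Silyl cleavage under the Swern conditions may be incomplete or unselective, or the chlorosulfonium salt may activate the thioglycoside. The fallback separates deprotection from oxidation. It sets out from 4 and comes back at 5. HF·pyridine buffered with pyridine (THF, 0 °C) should remove only the primary triethylsilyl group to give phenyl 3-O-(tert-butyldimethylsilyl)-2,4-bis-O-(triethylsilyl)-1-thio-β-D-glucopyranoside F8, and Dess–Martin periodinane with NaHCO3 in CH2Cl2 oxidises F8 to aldehyde 5.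

## Further compounds

F1 | step 11 | 2,4-di-O-benzoyl-3-O-(tert-butyldimethylsilyl)-6,7-dideoxy-D-gluco-hept-6-ynono-1,5-lactone | O=C1O[C@H](C#C)[C@@H](OC(=O)c2ccccc2)[C@H](O[Si](C)(C)C(C)(C)C)[C@H]1OC(=O)c1ccccc1
F2 | step 11 | 2,4,7-tri-O-benzoyl-3-O-(tert-butyldimethylsilyl)-6-deoxy-D-gluco-hept-6(Z)-enono-1,5-lactone | O=C1O[C@H](/C=C\OC(=O)c2ccccc2)[C@@H](OC(=O)c2ccccc2)[C@H](O[Si](C)(C)C(C)(C)C)[C@H]1OC(=O)c1ccccc1
F3 | step 11 | trimethylsilyl ketene acetal of F2 (1-trimethylsilyloxy-2-benzoyloxy glycal) | C[Si](C)(C)OC1=C(OC(=O)c2ccccc2)[C@@H](O[Si](C)(C)C(C)(C)C)[C@H](OC(=O)c2ccccc2)[C@@H](/C=C\OC(=O)c2ccccc2)O1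
F4 | step 11 | trimethylsilyl (1R,2R,5R,6S)-1,2,5-tris(benzoyloxy)-6-[(tert-butyldimethylsilyl)oxy]cyclohex-3-ene-1-carboxylate | C[Si](C)(C)OC(=O)[C@@]1(OC(=O)c2ccccc2)[C@H](OC(=O)c2ccccc2)C=C[C@@H](OC(=O)c2ccccc2)[C@@H]1O[Si](C)(C)C(C)(C)C
F5 | step 11 | (1R,2R,5R,6S)-1,2,5-tris(benzoyloxy)-6-[(tert-butyldimethylsilyl)oxy]cyclohex-3-ene-1-carboxylic acid | OC(=O)[C@@]1(OC(=O)c2ccccc2)[C@H](OC(=O)c2ccccc2)C=C[C@@H](OC(=O)c2ccccc2)[C@@H]1O[Si](C)(C)C(C)(C)C
F6 | step 10 | (Z)-alkenyl pinacolboronate of glycal 13 (Bpin on C7) | CC1(C)OB(/C=C\[C@H]2OC=C(OC(=O)c3ccccc3)[C@@H](O[Si](C)(C)C(C)(C)C)[C@@H]2OC(=O)c2ccccc2)OC1(C)C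
F7 | step 10 | potassium (Z)-alkenyltrifluoroborate of glycal 13 | [K+].F[B-](F)(F)/C=C\[C@H]1OC=C(OC(=O)c2ccccc2)[C@@H](O[Si](C)(C)C(C)(C)C)[C@@H]1OC(=O)c1ccccc1
F8 | step 4 | phenyl 3-O-(tert-butyldimethylsilyl)-2,4-bis-O-(triethylsilyl)-1-thio-β-D-glucopyranoside | c1ccccc1S[C@@H]1O[C@H](CO)[C@@H](O[Si](CC)(CC)CC)[C@H](O[Si](C)(C)C(C)(C)C)[C@H]1O[Si](CC)(CC)CC
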